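**Plan**

- Retrosynthesis: the pyrrole N1–C2 bond is cut and the formyl carbon is rejoined to N1, which turns the target into 4-docosylpyridine 1-oxide. The N–O bond and then the bond from pyridine C4 to the first CH2 of the chain are cut next, leading to 4-chloropyridine and docosylmagnesium bromide.
- Enabling feature: N1, C5, C4, C3 (with its docosyl chain) and C2 of the pyrrole ring, plus the formyl carbon on C2, are the six ring atoms of a pyridine (N, C6, C5, C4, C3, C2 in that order). That pyridine is symmetric about its N–C4 axis, so either α-carbon can be pushed out of the ring.
- Forward order: the chain is joined to the ready-made pyridine ring by an iron-catalysed Kumada coupling, the nitrogen is oxidised, and the pyrrole ring arises last by photochemical contraction of the six-membered ring.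
- Stereochemistry: the target has no stereocentre and no stereogenic double bond, so nothing has to be set. The only stereocentre on the way, C2 of a transient 2H-pyrrole, vanishes on tautomerisation.

Key step: step 5

Remark: 4-docosylpyridine 1-oxide is an amphiphile that will not dissolve in pure water, so the aqueous CuSO4 medium usual for this photoreaction is assumed to tolerate tert-butanol as co-solvent at millimolar dilution.

Step 1
Reactants: 1 4-chloropyridine hydrochloride
Product: 2 4-chloropyridine
Conditions: aq. NaOH (1.05 equiv), Et2O, 0 °C; dried over K2CO3, concentrated cold, used at once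
Reagents that add atoms: none
Why: Acid–base neutralisation of a pyridinium salt; cold, brief handling and immediate use should keep the free base from quaternising itself by intermolecular nucleophilic aromatic substitution.

Step 2
Reactants: 3 1-bromodocosane
Product: 4 docosylmagnesium bromide
Conditions: Mg turnings (1.5 equiv), I2 (cat.), THF, 45–50 °C, slow addition; about 0.4 M solution, titrated and kept warm
Reagents that add atoms: magnesium, [Mg]
Why: Grignard formation by insertion of magnesium into the primary C–Br bond; slow addition into warm THF keeps the bromide dilute at the metal surface, which should limit Wurtz coupling and keep the waxy reagent in solution.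

Step 3
Reactants: 2 4-chloropyridine; 4 docosylmagnesium bromide (1.2 equiv)
Product: 5 4-docosylpyridine
Conditions: Fe(acac)3 (5 mol%), THF/NMP, 0 °C to rt; aq. NH4Cl
Reagents that add atoms: none
Why: Iron-catalysed Kumada cross-coupling, for which chloropyridines are standard electrophiles; the C4–Cl bond of the electron-poor ring reacts readily with the low-valent iron species formed from Fe(acac)3 and the Grignard reagent, and with a primary alkyl group in THF/NMP the coupling should outrun β-hydride elimination.

Step 4
Reactants: 5 4-docosylpyridine
Product: 6 4-docosylpyridine 1-oxide
Conditions: mCPBA (1.2 equiv), CH2Cl2, 0 °C to rt; filtration through basic alumina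
Reagents that add atoms: mCPBA (3-chloroperoxybenzoic acid), O=C(OO)c1cccc(Cl)c1
Why: N-Oxidation by electrophilic oxygen transfer from the peracid to the pyridine nitrogen, the saturated chain being inert; alumina replaces the usual basic wash because the amphiphilic N-oxide would emulsify.

Step 5
Reactants: 6 4-docosylpyridine 1-oxide
Product: 10 3-docosyl-1H-pyrrole-2-carbaldehyde, via oxaziridine valence isomer 7 (not isolated), via 5-docosyl-1,2-oxazepine 8 (not isolated), via 3-docosyl-2H-pyrrole-2-carbaldehyde 9 (not isolated)
Conditions: hν (254 nm, low-pressure Hg lamps, quartz), CuSO4·5H2O (2 equiv), t-BuOH/H2O (about 2:1), Ar, 35–40 °C, about 3 mM in 6, stopped at partial conversion, unreacted 6 recycled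
Reagents that add atoms: none
Why: Excitation of the N-oxide closes oxygen onto an α-carbon to give oxaziridine 7, and a six-electron electrocyclic opening of its ring-fusion N–C bond (the old N–C2 bond) gives 1,2-oxazepine 8. The weak N–O bond of 8 then breaks, assisted by coordination of divalent copper, old C2 becoming the aldehyde carbon while the electron-poor nitrogen bonds to old C3: a five-membered closure by 1,5-bonding across the N=C6–C5=C4–C3 unit (5-exo with respect to the C3=C2 enoxy bond, in sum a 1,3-shift of nitrogen from oxygen to carbon) that gives 2H-pyrrole 9. A hydrogen shift from C2 to nitrogen aromatises 9 to 10 and erases the only stereocentre formed, so no stereocontrol is needed. The closest known reaction type is the copper-assisted photochemical ring contraction of pyridine N-oxides, 4-alkyl members included, to pyrrole-2-carbaldehydes. Regiochemistry is fixed by the substrate, since the two α-carbons of 6 are equivalent and old C4 with its chain must end up as pyrrole C3. What the step needs is chemoselectivity against deoxygenation to 5, 2-pyridone formation and the 1,3-oxazepine channel, which the copper salt in a protic aqueous medium, irradiation into the N-oxide band and a stop at partial conversion should secure; the saturated chain carries no chromophore.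

**Compound list**

1 | 4-chloropyridine hydrochloride | Cl.Clc1ccncc1 | starting material
2 | 4-chloropyridine | Clc1ccncc1 | intermediate
3 | 1-bromodocosane | CCCCCCCCCCCCCCCCCCCCCCBr | starting material
4 | docosylmagnesium bromide | CCCCCCCCCCCCCCCCCCCCCC[Mg]Br | intermediate
5 | 4-docosylpyridine | CCCCCCCCCCCCCCCCCCCCCCc1ccncc1 | intermediate
6 | 4-docosylpyridine 1-oxide | CCCCCCCCCCCCCCCCCCCCCCc1cc[n+]([O-])cc1 | intermediate
7 | 4-docosyl-7-oxa-1-azabicyclo[4.1.0]hepta-2,4-diene (oxaziridine valence isomer of 6) | CCCCCCCCCCCCCCCCCCCCCCC1=CC2ON2C=C1 | intermediate
8 | 5-docosyl-1,2-oxazepine | CCCCCCCCCCCCCCCCCCCCCCC1=CC=NOC=C1 | intermediate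
9 | 3-docosyl-2H-pyrrole-2-carbaldehyde (racemic, transient) | CCCCCCCCCCCCCCCCCCCCCCC1=CC=NC1C=O | intermediate
10 | 3-docosyl-1H-pyrrole-2-carbaldehyde | CCCCCCCCCCCCCCCCCCCCCCc1cc[nH]c1C=O | target

**Step count and risks**

Total steps: 5. Longest linear sequence: 4 steps (steps 2, 3, 4 and 5 from 3; the branch from 1 joins at step 3).

Steps most likely to fail, with fallbacks:

First, step 5. The excited N-oxide may lose oxygen or leak into the pyridone and 1,3-oxazepine channels, and the aldehyde may be photolysed further. Aggregation of the amphiphile in aqueous alcohol may also scatter the light and keep the copper salt away from the chromophore. The fallback gives up the ring contraction and uses known pyrrole chemistry; it sets out from 3 and comes back at 10. Commercial 3-bromo-1-(triisopropylsilyl)-1H-pyrrole is treated with t-BuLi (2 equiv) in THF at −78 °C to give 1-(triisopropylsilyl)-1H-pyrrol-3-yllithium F1 by bromine–lithium exchange. Alkylation of this with 3 on warming to rt should give 3-docosyl-1-(triisopropylsilyl)-1H-pyrrole F2. TBAF in THF then removes the silyl group to give 3-docosyl-1H-pyrrole F3. Vilsmeier–Haack formylation (POCl3, DMF, then aq. NaOAc) is expected to go mainly to the α-position activated by the neighbouring chain and so to give 10; the isomer formylated at the remote α-position would be removed by chromatography.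

Second, step 3. Homocoupling of the Grignard reagent, β-hydride elimination with reduction of the chloride, or self-quaternisation of 2 before it couples may erode the cross-coupling. The fallback replaces cross-coupling by addition to an activated pyridine; it sets out from 4 and comes back at 5. Pyridine and phenyl chloroformate in THF at −20 °C give 1-(phenoxycarbonyl)pyridin-1-ium chloride F4. Reagent 4 adds to C4 of this salt in the presence of catalytic CuI (the iodide of monovalent copper) to give phenyl 4-docosyl-4H-pyridine-1-carboxylate F5. Oxidation with o-chloranil in toluene, followed by stirring with aq. NaOH, rearomatises the ring with loss of the carbamate and should give 5.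

Third, step 2. Wurtz coupling at the magnesium surface and precipitation of the waxy reagent may leave too little active Grignard reagent for step 3. The fallback avoids organomagnesium chemistry altogether; it sets out from 1 and comes back at 5, bypassing steps 1 to 3. Commercial 1-docosene is hydroborated with 9-BBN in THF to give 9-docosyl-9-borabicyclo[3.3.1]nonane F6. This is coupled in the same flask with 1 by a B-alkyl Suzuki–Miyaura reaction (Pd(OAc)2, SPhos, excess aq. K3PO4 to take up the HCl as well, THF, 65 °C) to give 5.

**Further compounds**

F1 | step 5 | 1-(triisopropylsilyl)-1H-pyrrol-3-yllithium | [Li]c1ccn(c1)[Si](C(C)C)(C(C)C)C(C)C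
F2 | step 5 | 3-docosyl-1-(triisopropylsilyl)-1H-pyrrole | CCCCCCCCCCCCCCCCCCCCCCc1ccn(c1)[Si](C(C)C)(C(C)C)C(C)C
F3 | step 5 | 3-docosyl-1H-pyrrole | CCCCCCCCCCCCCCCCCCCCCCc1cc[nH]c1
F4 | step 3 | 1-(phenoxycarbonyl)pyridin-1-ium chloride | O=C(Oc1ccccc1)[n+]1ccccc1.[Cl-]
F5 | step 3 | phenyl 4-docosyl-4H-pyridine-1-carboxylate | CCCCCCCCCCCCCCCCCCCCCCC1C=CN(C=C1)C(=O)Oc1ccccc1
F6 | step 2 | 9-docosyl-9-borabicyclo[3.3.1]nonane | CCCCCCCCCCCCCCCCCCCCCCB1C2CCCC1CCC2
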